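Pooled over the delta samples, target made up 44.8% of target plus isomer of the product, and I carried this share forward as the split. In these flasks, starting material binds free catalyst as catalyst intermediate A, partner converts that to catalyst intermediate B, which releases target and free catalyst, and target interconverts with its isomer.

in all of them: starting material 0.25 M
- alpha: partner 0.175 M (fed, over 15 h); free catalyst 0.88 mM; temperature −15 °C; run made earlier; the fed solution adds 0.10 times the starting volume
- delta: partner 0.175 M (fed, over 15 h); free catalyst 1.9 mM; temperature 0 °C; run made earlier; the fed solution adds 0.10 times the starting volume
- winter: partner 0.175 M; free catalyst 1.5 mM; temperature 0 °C; everything together at the start, the whole solution of partner included, so that from the start the volume is larger by 0.10 times the starting volume; time 40 h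
- autumn: partner 0.175 M (fed, over 15 h); free catalyst 2.5 mM; temperature 0 °C; the fed solution adds 0.10 times the starting volume; time 25 h

- alpha (time / h: target / %, isomer of the product / %): 10.0: 2, 4; 20.0: 2, 2; 30.0: 7, 4; 40.0: 3, 7; 48.0: 5, 7
- delta (time / h: target / %, isomer of the product / %): 2.00: 1, 2; 6.00: 4, 6; 12.0: 14, 20; 20.0: 29, 32; 25.0: 30, 36

(readings scatter by 2 percentage points)

- amounts are per litre of the starting volume; all of the dose is in the solution fed
- what was read earlier has a scatter of 2 percentage points, one standard deviation
- reactions considered so far: starting material + free catalyst <-> catalyst intermediate A; partner + catalyst intermediate A -> catalyst intermediate B; catalyst intermediate B -> free catalyst + target; target <-> isomer of the product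

1. the flask that ends with the higher share of target in all that became target or isomer of the product, or "neither" when 2 percentage points or less lies between them (winter / autumn / neither)
2. share of target in all that became target or isomer of the product, winter
3. share of target in all that became target or isomer of the product, autumn

First I asked whether the split was a race or a balance. Isomer of the product, which forms from target, already read higher than target in delta at 12.0 h. From then to 25.0 h, the sum of the two in delta grew to twice its size, while the share moved from 41.2% to 45.5%. With a scatter of 2 percentage points on each reading, I could not call that a rise, so I read a balance: thermodynamic control.

Then I asked whether that balance applied to winter and autumn. Both stood at 0 °C, like delta, so I expected catalyst, feed and time to change how fast material arrived, not how it divided. So I put both winter and autumn at the split of 44.8%, a difference within 2 points.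

The forecast gave 45% for winter, 45% for autumn and neither, from the same readings, holding that “target and isomer seem to equilibrate quickly compared with product formation”.

The flasks gave 43.5% for winter and 43.6% for autumn, so the answer is neither.

    starting material + free catalyst ⇌ catalyst intermediate A (K = 260 /M, k = 880 /M/h, Ea = 58.0 kJ/mol, ΔH = −7.00 kJ/mol)
    partner + catalyst intermediate A → catalyst intermediate B (k = 250 /M/h, Ea = 54.0 kJ/mol)
    catalyst intermediate B → free catalyst + target (k = 8.90 /h, Ea = 86.0 kJ/mol)
    target ⇌ isomer of the product (K = 1.30, k = 0.980 /h, Ea = 76.0 kJ/mol, ΔH = −9.00 kJ/mol)
    (constants at 0 °C)

In autumn the share stands there because isomer of the product returns to target: removing that back reaction took the share from 43.6% to 0.371%. Take winter with 0.10 M of partner instead. Counting one target or isomer per partner, the split gives 17.9% of the starting material as target. The computed flask ended with 17.4% target, a share of 43.5%.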